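**Retrosynthetic overview**
- The ten-membered ring is closed last at C6–C7, the bond that joins C1 to C10 of the farnesyl chain. A Pd(0)-ionised allylic acetate is attacked by the distal allylstannane (SE2'), and tin leaves from C12 in place of the proton lost on the way to germacrene A, which unveils the isopropenyl group. A free allyl cation is avoided because the C15 ester deactivates it and the oxirane would trap it.
- The open-chain precursor comes from cross-metathesis of a terminal alkene with methallyltributylstannane.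
- The threo epoxy acetate comes from Mitsunobu inversion (AcOH) of an erythro epoxy alcohol, which comes from a matched Ti/tartrate hydroxyl-directed epoxidation of the C1=C10 alkene, after a Keck allylation that sets C9.
- The enal comes from a Baylis–Hillman reaction with acrolein followed by acylative 1,3-transposition, which installs the isobutyrate and the E alkene; the aldehyde comes from a Claisen rearrangement and a cross-metathesis.
- Ring order: oxirane first (step 6, acyclic stereocontrol), carbocycle last (step 9, which also sets C7).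

Assumption: locants C1–C15 follow germacrane numbering (ring C1–C10; C14 = CH2O-isobutyrate carbon on C10; C15 = ester carbon on C4; C11–C13 = isopropenyl on C7), and compounds 1 and 15 are taken as commercial.

**Route**

Step 1
Reactants: 1 methyl 2-(hydroxymethyl)prop-2-enoate; 2 ethoxyethene (ethyl vinyl ether)
Product: 4 methyl 2-methylidene-5-oxopentanoate, via allyl vinyl ether 3 (not isolated)
Conditions: Pd(OAc)2/1,10-phenanthroline (2 mol%), 2 (20 equiv), rt; evaporate; PhMe, BHT (cat.), 130 °C, sealed tube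
Reagents that add atoms: none
Why: Pd(II)-catalysed vinyl transfer gives the allyl vinyl ether, and its aliphatic Claisen [3,3] rearrangement (driven by C=O formation) carries the acrylate CH2 into the chain and leaves a new 1,1-disubstituted alkene; no stereocentre is formed.

Step 2
Reactants: 4 methyl 2-methylidene-5-oxopentanoate; 5 (2Z)-but-2-ene-1,4-diyl diacetate
Product: 6 methyl (2E)-2-[2-(acetyloxy)ethylidene]-5-oxopentanoate
Conditions: Hoveyda–Grubbs II (5 mol%), 5 (3 equiv), CH2Cl2, 40 °C
Reagents that add atoms: none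
Why: Olefin cross-metathesis of a methacrylate-type alkene with an allylic acetate donor gives the trisubstituted enoate as the thermodynamic E isomer (CH2OAc trans to CO2Me), which is the ring-cis C4=C5 geometry of the target; Ru carbenes tolerate the aldehyde.

Step 3
Reactants: 6 methyl (2E)-2-[2-(acetyloxy)ethylidene]-5-oxopentanoate; 7 prop-2-enal (acrolein)
Product: 8 methyl (2E)-2-[2-(acetyloxy)ethylidene]-6-formyl-5-hydroxyhept-6-enoate (racemic at C5)
Conditions: 7 (2 equiv, slow addition), DABCO (20 mol%), THF, 0 °C to rt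
Reagents that add atoms: none
Why: Morita–Baylis–Hillman reaction, in which the DABCO–acrolein ammonium enolate adds to the aliphatic aldehyde while the α,β-disubstituted enoate cannot act as donor; the racemic carbinol centre is erased in step 4.

Step 4
Reactants: 8 methyl (2E)-2-[2-(acetyloxy)ethylidene]-6-formyl-5-hydroxyhept-6-enoate
Product: 10 methyl (2E,5E)-2-[2-(acetyloxy)ethylidene]-6-formyl-7-[(2-methylpropanoyl)oxy]hept-5-enoate, via secondary isobutyrate 9 (not isolated)
Conditions: (i-PrCO)2O (1.3 equiv), DMAP (10 mol%), Et3N, CH2Cl2, 0 °C; then DABCO (30 mol%), rt to 40 °C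
Reagents that add atoms: 2-methylpropanoic anhydride CC(C)C(=O)OC(=O)C(C)C
Why: O-acylation followed by DABCO-catalysed SN2'–SN2' 1,3-transposition of the Baylis–Hillman ester gives the thermodynamic trisubstituted enal with the isobutyrate on the primary carbon and the chain trans to CHO (E), so that C14 is cis to C2 as the target requires.

Step 5
Reactants: 10 methyl (2E,5E)-2-[2-(acetyloxy)ethylidene]-6-formyl-7-[(2-methylpropanoyl)oxy]hept-5-enoate; 11 tributyl(prop-2-en-1-yl)stannane
Product: 12 methyl (2E,5E,7R)-2-[2-(acetyloxy)ethylidene]-7-hydroxy-6-{[(2-methylpropanoyl)oxy]methyl}deca-5,9-dienoate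
Conditions: (R)-BINOL (20 mol%), Ti(OiPr)4 (10 mol%), 4 Å MS, CH2Cl2, −20 °C; aq. NaHCO3
Reagents that add atoms: none
Why: Keck asymmetric allylation adds allyl 1,2 to the enal from the Re face with (R)-BINOL (same sense as benzaldehyde to the (R)-carbinol), which sets C9 as R, the epimer needed before the inversion in step 7; the esters are inert.

Step 6
Reactants: 12 methyl (2E,5E,7R)-2-[2-(acetyloxy)ethylidene]-7-hydroxy-6-{[(2-methylpropanoyl)oxy]methyl}deca-5,9-dienoate
Product: 13 methyl (2E)-2-[2-(acetyloxy)ethylidene]-4-[(2R,3R)-3-[(1R)-1-hydroxybut-3-en-1-yl]-3-{[(2-methylpropanoyl)oxy]methyl}oxiran-2-yl]butanoate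
Conditions: Ti(OiPr)4 (15 mol%), D-(−)-diisopropyl tartrate (18 mol%), t-BuOOH (1.5 equiv), 4 Å MS, CH2Cl2, −20 °C
Reagents that add atoms: tert-butyl hydroperoxide CC(C)(C)OO
Why: Sharpless epoxidation of a secondary allylic alcohol in the matched (fast-reacting) pairing of the (R)-carbinol with D-(−)-DIPT gives the erythro epoxy alcohol, setting C1 and C10 and raising the ee by kinetic resolution; only the allylic-alcohol alkene reacts (terminal vinyl and enoate are untouched).

Step 7
Reactants: 13 methyl (2E)-2-[2-(acetyloxy)ethylidene]-4-[(2R,3R)-3-[(1R)-1-hydroxybut-3-en-1-yl]-3-{[(2-methylpropanoyl)oxy]methyl}oxiran-2-yl]butanoate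
Product: 14 methyl (2E)-2-[2-(acetyloxy)ethylidene]-4-[(2R,3S)-3-[(1S)-1-(acetyloxy)but-3-en-1-yl]-3-{[(2-methylpropanoyl)oxy]methyl}oxiran-2-yl]butanoate
Conditions: PPh3 (2 equiv), DIAD (2 equiv), AcOH (2 equiv), PhMe, 0 °C to rt
Reagents that add atoms: acetic acid CC(=O)O
Why: Mitsunobu esterification inverts C9 by SN2 attack of acetate, turning erythro into the required threo relationship and installing the acetate in the same operation; the epoxide and esters survive the neutral conditions (the descriptor at the oxirane carbon changes from R to S only because the CIP ranking changes).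

Step 8
Reactants: 14 methyl (2E)-2-[2-(acetyloxy)ethylidene]-4-[(2R,3S)-3-[(1S)-1-(acetyloxy)but-3-en-1-yl]-3-{[(2-methylpropanoyl)oxy]methyl}oxiran-2-yl]butanoate; 15 tributyl(2-methylprop-2-en-1-yl)stannane
Product: 16 methyl (2E)-2-[2-(acetyloxy)ethylidene]-4-[(2R,3S)-3-[(1S,3E)-1-(acetyloxy)-4-methyl-5-(tributylstannyl)pent-3-en-1-yl]-3-{[(2-methylpropanoyl)oxy]methyl}oxiran-2-yl]butanoate (E/Z mixture, E drawn; both isomers converge in step 9)
Conditions: 15 (5 equiv), Hoveyda–Grubbs II (10 mol%), CH2Cl2, 40 °C; chromatography on Et3N-deactivated silica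
Reagents that add atoms: none
Why: Cross-metathesis of the only terminal alkene with a 1,1-disubstituted partner builds the trisubstituted allylstannane in which C7 is the γ-carbon; the trisubstituted enoate and the epoxide do not engage the Ru carbene.

Step 9
Reactants: 16 methyl (2E)-2-[2-(acetyloxy)ethylidene]-4-[(2R,3S)-3-[(1S,3E)-1-(acetyloxy)-4-methyl-5-(tributylstannyl)pent-3-en-1-yl]-3-{[(2-methylpropanoyl)oxy]methyl}oxiran-2-yl]butanoate
Product: 17 methyl (1R,4E,7S,9S,10S)-9-(acetyloxy)-1,10-epoxy-14-[(2-methylpropanoyl)oxy]germacra-4,11(13)-dien-15-oate (CNP0372928.1)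
Conditions: Pd(PPh3)4 (10 mol%), DMF, 60–80 °C, 2 mM, syringe-pump addition
Reagents that add atoms: none
Why: Proposed new method: Pd(0) ionises the allylic acetate to a 1-(methoxycarbonyl)-π-allyl complex (the counterpart of farnesyl diphosphate ionisation), the allylstannane attacks through its γ-carbon C7 (SE2') at the unhindered terminus C6, and Bu3Sn leaves from C12 to give the ten-membered ring and the isopropenyl group; the closest known reaction is the Pd-catalysed intramolecular allylstannane–allyl acetate (Stille-type) coupling used for five- and six-membered rings, C7 is set under substrate control by C9 (predicted cis-1,3, both groups pseudo-equatorial, not yet demonstrated), and the syn-ester π-allyl is expected to keep the C4=C5 geometry.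

**Compound list**
1 | methyl 2-(hydroxymethyl)prop-2-enoate | C=C(CO)C(=O)OC | starting material
2 | ethoxyethene (ethyl vinyl ether) | C=COCC | starting material
3 | methyl 2-[(ethenyloxy)methyl]prop-2-enoate | C=COCC(=C)C(=O)OC | intermediate
4 | methyl 2-methylidene-5-oxopentanoate | C=C(CCC=O)C(=O)OC | intermediate
5 | (2Z)-but-2-ene-1,4-diyl diacetate | CC(=O)OC/C=C\COC(C)=O | starting material
6 | methyl (2E)-2-[2-(acetyloxy)ethylidene]-5-oxopentanoate | COC(=O)/C(CCC=O)=C/COC(C)=O | intermediate
7 | prop-2-enal (acrolein) | C=CC=O | starting material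
8 | methyl (2E)-2-[2-(acetyloxy)ethylidene]-6-formyl-5-hydroxyhept-6-enoate (racemic at C5) | COC(=O)/C(CCC(O)C(=C)C=O)=C/COC(C)=O | intermediate
9 | methyl (2E)-2-[2-(acetyloxy)ethylidene]-6-formyl-5-[(2-methylpropanoyl)oxy]hept-6-enoate (racemic at C5) | COC(=O)/C(CCC(OC(=O)C(C)C)C(=C)C=O)=C/COC(C)=O | intermediate
10 | methyl (2E,5E)-2-[2-(acetyloxy)ethylidene]-6-formyl-7-[(2-methylpropanoyl)oxy]hept-5-enoate | COC(=O)/C(CC/C=C(/C=O)COC(=O)C(C)C)=C/COC(C)=O | intermediate
11 | tributyl(prop-2-en-1-yl)stannane | C=CC[Sn](CCCC)(CCCC)CCCC | starting material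
12 | methyl (2E,5E,7R)-2-[2-(acetyloxy)ethylidene]-7-hydroxy-6-{[(2-methylpropanoyl)oxy]methyl}deca-5,9-dienoate | COC(=O)/C(CC/C=C(COC(=O)C(C)C)/[C@H](O)CC=C)=C/COC(C)=O | intermediate
13 | methyl (2E)-2-[2-(acetyloxy)ethylidene]-4-[(2R,3R)-3-[(1R)-1-hydroxybut-3-en-1-yl]-3-{[(2-methylpropanoyl)oxy]methyl}oxiran-2-yl]butanoate | COC(=O)/C(CC[C@H]1O[C@]1(COC(=O)C(C)C)[C@H](O)CC=C)=C/COC(C)=O | intermediate
14 | methyl (2E)-2-[2-(acetyloxy)ethylidene]-4-[(2R,3S)-3-[(1S)-1-(acetyloxy)but-3-en-1-yl]-3-{[(2-methylpropanoyl)oxy]methyl}oxiran-2-yl]butanoate | COC(=O)/C(CC[C@H]1O[C@]1(COC(=O)C(C)C)[C@@H](OC(C)=O)CC=C)=C/COC(C)=O | intermediate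
15 | tributyl(2-methylprop-2-en-1-yl)stannane | C=C(C)C[Sn](CCCC)(CCCC)CCCC | starting material
16 | methyl (2E)-2-[2-(acetyloxy)ethylidene]-4-[(2R,3S)-3-[(1S,3E)-1-(acetyloxy)-4-methyl-5-(tributylstannyl)pent-3-en-1-yl]-3-{[(2-methylpropanoyl)oxy]methyl}oxiran-2-yl]butanoate | COC(=O)/C(CC[C@H]1O[C@]1(COC(=O)C(C)C)[C@@H](OC(C)=O)C/C=C(\C)C[Sn](CCCC)(CCCC)CCCC)=C/COC(C)=O | intermediate
17 | methyl (1R,4E,7S,9S,10S)-9-(acetyloxy)-1,10-epoxy-14-[(2-methylpropanoyl)oxy]germacra-4,11(13)-dien-15-oate | C=C(C)[C@H]1C/C=C(/C(=O)OC)CC[C@H]2O[C@]2(COC(=O)C(C)C)[C@@H](OC(C)=O)C1 | target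

**Totals**
Total step count: 9. Longest linear sequence: 9 steps (from 1).

**Steps most likely to fail, with fallbacks**

Step 9 (ring closure: ring size, regiochemistry and C7 configuration are unproven). The fallback sets out from 16 and returns at 17, closing the same bond in the aldehyde mode. Lipase alcoholysis (CAL-B, n-BuOH, MTBE) removes only the unhindered primary allylic acetate of 16 to give the C6 alcohol F5. MnO2 in CH2Cl2 oxidises it to the (E)-4-oxo-enoate aldehyde F6. Sc(OTf)3 (10 mol%, CH2Cl2, −40 °C, 1 mM) then promotes intramolecular allylstannane–aldehyde SE2' addition to the 6-hydroxy macrocycle F7 (either C6 epimer serves). Methyl chloroformate/pyridine gives the 6-methyl carbonate F8, and Pd(PPh3)4/Bu3SnH removes the allylic oxygen with hydride delivery to C6, keeping the enoate conjugated and giving 17.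

Step 8 (cross-metathesis with a 1,1-disubstituted allylstannane may be sluggish or suffer destannylation). The fallback sets out from 14 and returns at 16. Cross-metathesis of 14 with 2-methylbut-2-ene (Grubbs II) gives the prenyl compound F3. Ene-type allylic chlorination of this electron-rich trisubstituted alkene (NCS, cat. PhSeCl, CH2Cl2) gives the transposed secondary allylic chloride F4. Pd2(dba)3/hexabutyldistannane then stannylates the chloride (which undergoes oxidative addition faster than the acetate) with allylic transposition to the primary stannane 16.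

Step 7 (Mitsunobu inversion with acetic acid at a carbinol next to a fully substituted oxirane carbon). The fallback sets out from 10 and returns at 14 without any inversion. Keck allylation of 10 with (S)-BINOL gives the (7S)-homoallylic alcohol F1. Ac2O/DMAP gives the (7S)-acetate F2, which already has the final C9 configuration. Reagent-controlled Shi epoxidation (D-fructose-derived ketone, Oxone, pH 10.5, MeCN/DMM/H2O) of the only trisubstituted non-conjugated alkene then gives 14.

**Further compounds**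
F1 | step 7 | methyl (2E,5E,7S)-2-[2-(acetyloxy)ethylidene]-7-hydroxy-6-{[(2-methylpropanoyl)oxy]methyl}deca-5,9-dienoate | COC(=O)/C(CC/C=C(COC(=O)C(C)C)/[C@@H](O)CC=C)=C/COC(C)=O
F2 | step 7 | methyl (2E,5E,7S)-7-(acetyloxy)-2-[2-(acetyloxy)ethylidene]-6-{[(2-methylpropanoyl)oxy]methyl}deca-5,9-dienoate | COC(=O)/C(CC/C=C(COC(=O)C(C)C)/[C@@H](OC(C)=O)CC=C)=C/COC(C)=O
F3 | step 8 | methyl (2E)-2-[2-(acetyloxy)ethylidene]-4-[(2R,3S)-3-[(1S)-1-(acetyloxy)-4-methylpent-3-en-1-yl]-3-{[(2-methylpropanoyl)oxy]methyl}oxiran-2-yl]butanoate | COC(=O)/C(CC[C@H]1O[C@]1(COC(=O)C(C)C)[C@@H](OC(C)=O)CC=C(C)C)=C/COC(C)=O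
F4 | step 8 | methyl (2E)-2-[2-(acetyloxy)ethylidene]-4-[(2R,3S)-3-[(1S)-1-(acetyloxy)-3-chloro-4-methylpent-4-en-1-yl]-3-{[(2-methylpropanoyl)oxy]methyl}oxiran-2-yl]butanoate (both CHCl epimers) | COC(=O)/C(CC[C@H]1O[C@]1(COC(=O)C(C)C)[C@@H](OC(C)=O)CC(Cl)C(C)=C)=C/COC(C)=O
F5 | step 9 | methyl (2E)-4-[(2R,3S)-3-[(1S,3E)-1-(acetyloxy)-4-methyl-5-(tributylstannyl)pent-3-en-1-yl]-3-{[(2-methylpropanoyl)oxy]methyl}oxiran-2-yl]-2-(2-hydroxyethylidene)butanoate | COC(=O)/C(CC[C@H]1O[C@]1(COC(=O)C(C)C)[C@@H](OC(C)=O)C/C=C(\C)C[Sn](CCCC)(CCCC)CCCC)=C/CO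
F6 | step 9 | methyl (2E)-4-[(2R,3S)-3-[(1S,3E)-1-(acetyloxy)-4-methyl-5-(tributylstannyl)pent-3-en-1-yl]-3-{[(2-methylpropanoyl)oxy]methyl}oxiran-2-yl]-2-(2-oxoethylidene)butanoate | COC(=O)/C(CC[C@H]1O[C@]1(COC(=O)C(C)C)[C@@H](OC(C)=O)C/C=C(\C)C[Sn](CCCC)(CCCC)CCCC)=C/C=O
F7 | step 9 | 6-hydroxy derivative of 17 (configuration at C1, C7, C9 and C10 as in 17; either C6 epimer) | C=C(C)[C@H]1C(O)/C=C(/C(=O)OC)CC[C@H]2O[C@]2(COC(=O)C(C)C)[C@@H](OC(C)=O)C1
F8 | step 9 | 6-[(methoxycarbonyl)oxy] derivative of 17 (configuration at C1, C7, C9 and C10 as in 17; either C6 epimer) | C=C(C)[C@H]1C(OC(=O)OC)/C=C(/C(=O)OC)CC[C@H]2O[C@]2(COC(=O)C(C)C)[C@@H](OC(C)=O)C1
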